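The target is cut at the C8'–C9' single bond between the C7'=C8' ethene unit on ring B and the methyl-bearing C9'. Rings A and B are the same (3S,4S)-diol and differ only in the oxidation level of C7–C8, so one building block, ethynyl diol 8, serves both ends. On the ring A side its triple bond is coupled to a symmetric C18 diiodide. In the key step its C7'≡C8' triple bond is syn-hydrostannylated in the flask to the E-alkenylstannane, which Stille coupling joins to the C9' iodide of iodo-heptaenyne 14. One operation thus sets the C7'=C8' geometry and forms C8'–C9', with no protecting groups.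

Key step: step 11

Remark: carotenoid numbering is used (ring A C1–C6 carries C7≡C8, ring B C1'–C6' carries C7'=C8'); 1, 4, 9 and 12 are commercial; polyenes 13, 14 and 16 are handled under argon in the dark; the sense of induction in step 1 is assumed from the CH/π model of the transfer-hydrogenation catalyst with the C2=C3 alkene in the aryl role, and the mirror-image ligand would be used if it proved opposite.

Step 1
Reactants: 1 2,6,6-trimethylcyclohex-2-ene-1,4-dione
Product: 2 (4S)-4-hydroxy-2,6,6-trimethylcyclohex-2-en-1-one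
Conditions: RuCl[(S,S)-TsDPEN](p-cymene) (cat.), KOH (cat.), iPrOH, rt
Reagents that add atoms: none
Why: Noyori asymmetric transfer hydrogenation should reduce only the C4 carbonyl, which is flanked by CH2 and CH=, and leave the C1 carbonyl shielded by the gem-dimethyl carbon, with the chiral Ru–H/N–H catalyst setting the (S)-carbinol that later becomes C3 and C3'.

Step 2
Reactants: 2 (4S)-4-hydroxy-2,6,6-trimethylcyclohex-2-en-1-one
Product: 3 (4S)-4-[(tert-butyldimethylsilyl)oxy]-2,6,6-trimethylcyclohex-2-en-1-one
Conditions: TBSCl, imidazole, DMF, rt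
Reagents that add atoms: tert-butyldimethylsilyl chloride, CC(C)(C)[Si](C)(C)Cl
Why: Imidazole-promoted O-silylation of the secondary allylic alcohol masks the oxygen against the Grignard reagent and the chromium oxidant of the next two steps.

Step 3
Reactants: 3 (4S)-4-[(tert-butyldimethylsilyl)oxy]-2,6,6-trimethylcyclohex-2-en-1-one; 4 ethynylmagnesium bromide
Product: 5 (4S)-4-[(tert-butyldimethylsilyl)oxy]-1-ethynyl-2,6,6-trimethylcyclohex-2-en-1-ol (mixture of C1 epimers)
Conditions: THF, 0 °C to rt; aqueous NH4Cl
Reagents that add atoms: none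
Why: Grignard 1,2-addition to the only remaining, non-enolisable carbonyl; the new carbinol centre may form as a mixture because step 4 turns it into an sp2 carbon.

Step 4
Reactants: 5 (4S)-4-[(tert-butyldimethylsilyl)oxy]-1-ethynyl-2,6,6-trimethylcyclohex-2-en-1-ol
Product: 6 (6S)-6-[(tert-butyldimethylsilyl)oxy]-3-ethynyl-2,4,4-trimethylcyclohex-2-en-1-one
Conditions: pyridinium chlorochromate [C5H5NH][CrO3Cl], NaOAc, 4 Å molecular sieves, CH2Cl2, rt
Reagents that add atoms: none
Why: Babler–Dauben oxidative 1,3-transposition: the tertiary allylic chromate ester undergoes a [3,3] shift to the secondary allylic chromate, which is oxidised to the enone, placing the ethynyl group on the tetrasubstituted C5=C6 alkene and the carbonyl at C4 next to the untouched (S)-C3 centre.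

Step 5
Reactants: 6 (6S)-6-[(tert-butyldimethylsilyl)oxy]-3-ethynyl-2,4,4-trimethylcyclohex-2-en-1-one
Product: 7 (6S)-3-ethynyl-6-hydroxy-2,4,4-trimethylcyclohex-2-en-1-one
Conditions: aqueous HF, MeCN, 0 °C to rt
Reagents that add atoms: none
Why: Acidic fluoride desilylation frees the 3-OH needed as a directing group under non-basic conditions that should not enolise the α-ketol or racemise C3.

Step 6
Reactants: 7 (6S)-3-ethynyl-6-hydroxy-2,4,4-trimethylcyclohex-2-en-1-one
Product: 8 (1S,2S)-4-ethynyl-3,5,5-trimethylcyclohex-3-ene-1,2-diol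
Conditions: Me4N[BH(OAc)3], MeCN/AcOH, −30 °C to 0 °C
Reagents that add atoms: none
Why: Saksena–Evans hydroxyl-directed reduction: the 3-OH exchanges onto boron and hydride is delivered intramolecularly to the C4 carbonyl from the face of the C3 oxygen, so the new C4–OH should come out trans to it, that is (4S), by 1,2-relay from C3.

Step 7
Reactants: 9 but-2-yn-1-ol
Product: 10 (2E)-3-iodobut-2-en-1-ol
Conditions: iBu2AlH (2 equiv), Cp2ZrCl2, THF, 0 °C to rt; then I2, −78 °C to rt
Reagents that add atoms: iodine, II
Why: Hydrozirconation/iodinolysis: Cp2Zr(H)Cl formed in the flask adds syn across the alkyne with zirconium at C3, remote from the CH2 that carries the aluminium alkoxide, and iodine cleaves the C–Zr bond with retention to give the E-iodide.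

Step 8
Reactants: 10 (2E)-3-iodobut-2-en-1-ol
Product: 11 diethyl [(2E)-3-iodobut-2-en-1-yl]phosphonate
Conditions: P(OEt)3, ZnI2, THF, reflux
Reagents that add atoms: triethyl phosphite, CCOP(OCC)OCC
Why: Zinc iodide-mediated Michaelis–Arbuzov-type phosphonylation of the primary allylic alcohol proceeds by substitution at the CH2 carbon, so the E-alkenyl iodide, inert to phosphite without a transition metal, is carried through unchanged.

Step 9
Reactants: 11 diethyl [(2E)-3-iodobut-2-en-1-yl]phosphonate (2.2 equiv); 12 (2E,4E,6E)-2,7-dimethylocta-2,4,6-trienedial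
Product: 13 (2E,4E,6E,8E,10E,12E,14E)-2,15-diiodo-6,11-dimethylhexadeca-2,4,6,8,10,12,14-heptaene
Conditions: NaN(SiMe3)2, THF, −78 °C to 0 °C, dark
Reagents that add atoms: none
Why: Twofold Horner–Wadsworth–Emmons olefination: the allylic phosphonate anion attacks each aldehyde through its α-carbon and phosphate elimination should give the E-configured C11=C12 and C11'=C12' bonds, the all-E diiodide being purified by crystallisation.

Step 10
Reactants: 8 (1S,2S)-4-ethynyl-3,5,5-trimethylcyclohex-3-ene-1,2-diol; 13 (2E,4E,6E,8E,10E,12E,14E)-2,15-diiodo-6,11-dimethylhexadeca-2,4,6,8,10,12,14-heptaene (3 equiv)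
Product: 14 (1S,2S)-4-[(3E,5E,7E,9E,11E,13E,15E)-16-iodo-3,7,12-trimethylheptadeca-3,5,7,9,11,13,15-heptaen-1-yn-1-yl]-3,5,5-trimethylcyclohex-3-ene-1,2-diol
Conditions: Pd(PPh3)4 (cat.), CuI (cat.), iPr2NH, THF, rt, dark; unreacted 13 recovered
Reagents that add atoms: none
Why: Sonogashira coupling of the terminal alkyne with an alkenyl iodide retains the C9=C10 geometry and tolerates the free diol; the excess of the symmetric diiodide should hold the reaction at mono-coupling.

Step 11
Reactants: 8 (1S,2S)-4-ethynyl-3,5,5-trimethylcyclohex-3-ene-1,2-diol (1.5 equiv); 14 (1S,2S)-4-[(3E,5E,7E,9E,11E,13E,15E)-16-iodo-3,7,12-trimethylheptadeca-3,5,7,9,11,13,15-heptaen-1-yn-1-yl]-3,5,5-trimethylcyclohex-3-ene-1,2-diol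
Product: 16 (all-E)-(3S,4S,3'S,4'S)-7,8-didehydro-β,β-carotene-3,4,3',4'-tetrol (target), via E-alkenylstannane 15 (not isolated)
Conditions: 8, Bu3SnH (slow addition), PdCl2(PPh3)2 (cat.), THF, 0 °C to rt until the tin hydride is consumed; then 14, Pd2(dba)3 (cat.), AsPh3, NMP, 40 °C, dark
Reagents that add atoms: none
Why: Zerovalent palladium adds the Sn–H bond of Bu3SnH syn across the terminal C7'≡C8' triple bond of 8, tin going to the terminal C8' because C7' is shielded by the tetrasubstituted C5'=C6' ring alkene and the C1' gem-dimethyl group, which gives E-alkenylstannane 15; in the same flask oxidative addition of the C9'–I bond of 14 to zerovalent palladium, tin-to-palladium transmetallation and reductive elimination (Migita–Kosugi–Stille coupling) form C8'–C9' with retention at both sp2 carbons. The closest known reaction type is the one-pot palladium-catalysed hydrostannation/Stille sequence of terminal alkynes with alkenyl iodides. No ring is closed and no stereocentre is created; the four carbinol centres come in unchanged from 8. The step needs regioselectivity (distal tin, secured by the bulk at C6'; any proximal stannane would be too hindered to transmetallate), retention of all E double bonds (neutral conditions, AsPh3 ligand, darkness), and chemoselectivity for the iodide over the internal C7≡C8 triple bond and the free hydroxyls (the tin hydride is consumed before 14 is added, and organostannanes tolerate OH).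

Compound list
1 | 2,6,6-trimethylcyclohex-2-ene-1,4-dione | CC1=CC(=O)CC(C)(C)C1=O | starting material
2 | (4S)-4-hydroxy-2,6,6-trimethylcyclohex-2-en-1-one | CC1=C[C@@H](O)CC(C)(C)C1=O | intermediate
3 | (4S)-4-[(tert-butyldimethylsilyl)oxy]-2,6,6-trimethylcyclohex-2-en-1-one | CC1=C[C@@H](O[Si](C)(C)C(C)(C)C)CC(C)(C)C1=O | intermediate
4 | ethynylmagnesium bromide | C#C[Mg]Br | starting material
5 | (4S)-4-[(tert-butyldimethylsilyl)oxy]-1-ethynyl-2,6,6-trimethylcyclohex-2-en-1-ol, C1 epimers | CC1=C[C@@H](O[Si](C)(C)C(C)(C)C)CC(C)(C)C1(O)C#C | intermediate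
6 | (6S)-6-[(tert-butyldimethylsilyl)oxy]-3-ethynyl-2,4,4-trimethylcyclohex-2-en-1-one | CC1=C(C#C)C(C)(C)C[C@H](O[Si](C)(C)C(C)(C)C)C1=O | intermediate
7 | (6S)-3-ethynyl-6-hydroxy-2,4,4-trimethylcyclohex-2-en-1-one | CC1=C(C#C)C(C)(C)C[C@H](O)C1=O | intermediate
8 | (1S,2S)-4-ethynyl-3,5,5-trimethylcyclohex-3-ene-1,2-diol | CC1=C(C#C)C(C)(C)C[C@H](O)[C@H]1O | intermediate
9 | but-2-yn-1-ol | CC#CCO | starting material
10 | (2E)-3-iodobut-2-en-1-ol | C/C(I)=C\CO | intermediate
11 | diethyl [(2E)-3-iodobut-2-en-1-yl]phosphonate | CCOP(=O)(OCC)C/C=C(\C)I | intermediate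
12 | (2E,4E,6E)-2,7-dimethylocta-2,4,6-trienedial | O=C/C(C)=C/C=C/C=C(\C)C=O | starting material
13 | (2E,4E,6E,8E,10E,12E,14E)-2,15-diiodo-6,11-dimethylhexadeca-2,4,6,8,10,12,14-heptaene | I/C(C)=C/C=C/C(C)=C/C=C/C=C(C)/C=C/C=C(\C)I | intermediate
14 | (1S,2S)-4-[(3E,5E,7E,9E,11E,13E,15E)-16-iodo-3,7,12-trimethylheptadeca-3,5,7,9,11,13,15-heptaen-1-yn-1-yl]-3,5,5-trimethylcyclohex-3-ene-1,2-diol | CC1=C(C#C/C(C)=C/C=C/C(C)=C/C=C/C=C(C)/C=C/C=C(\C)I)C(C)(C)C[C@H](O)[C@H]1O | intermediate
15 | (1S,2S)-3,5,5-trimethyl-4-[(E)-2-(tributylstannyl)ethenyl]cyclohex-3-ene-1,2-diol | CCCC[Sn](CCCC)(CCCC)/C=C/C1=C(C)[C@H](O)[C@@H](O)CC1(C)C | intermediate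
16 | (all-E)-(3S,4S,3'S,4'S)-7,8-didehydro-β,β-carotene-3,4,3',4'-tetrol | CC1=C(C#C/C(C)=C/C=C/C(C)=C/C=C/C=C(C)/C=C/C=C(C)/C=C/C2=C(C)[C@H](O)[C@@H](O)CC2(C)C)C(C)(C)C[C@H](O)[C@H]1O | target

Total step count: 11. Longest linear sequence: 8 steps (steps 1 to 6, then 10 and 11).

Steps most likely to fail

Step 11. The hydrostannation may place tin partly at the ring-bound carbon, residual tin hydride may reduce the C9'–I bond, or the polyene may isomerise or homocouple during the coupling. The fallback sets out from 8 and isolates the organometallic partner. Copper-catalysed protoboration of 8 (B2pin2, CuCl, Xantphos, NaOtBu, MeOH, THF, rt) should give (1S,2S)-3,5,5-trimethyl-4-[(E)-2-(4,4,5,5-tetramethyl-1,3,2-dioxaborolan-2-yl)ethenyl]cyclohex-3-ene-1,2-diol F1, which can be purified from any regioisomer. Suzuki–Miyaura coupling of F1 with 14 (Pd(OAc)2, SPhos, aqueous K3PO4, THF, rt, dark) then comes back to the route at 16.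

Step 10. Statistical over-coupling to the bis-alkynyl heptaene, together with poor solubility and light-induced decomposition of the diiodide, may erode the mono-coupling. The fallback sets out from 8, 11 and 12 and avoids 13 altogether. Sonogashira coupling of 8 with 11 (Pd(PPh3)4, CuI, iPr2NH, THF) should give diethyl [(2E)-5-[(3S,4S)-3,4-dihydroxy-2,6,6-trimethylcyclohex-1-en-1-yl]-3-methylpent-2-en-4-yn-1-yl]phosphonate F2. Mono-olefination of excess 12 with the anion of 11 (NaN(SiMe3)2, THF, −78 °C) should give (2E,4E,6E,8E,10E)-11-iodo-2,7-dimethyldodeca-2,4,6,8,10-pentaenal F3. Horner–Wadsworth–Emmons reaction of F2 (deprotonated with three equivalents of NaN(SiMe3)2 to cover the two hydroxyls) with F3 comes back to the route at 14.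

Step 6. Intermolecular hydride transfer may compete with the intramolecular delivery and lower the facial selectivity, or the α-ketol may epimerise through its enediol. The fallback sets out from 6 and replaces substrate direction by reagent control. Corey–Bakshi–Shibata reduction of 6 with (S)-2-methyl-CBS-oxazaborolidine ((S)-1-methyl-3,3-diphenylhexahydropyrrolo[1,2-c][1,3,2]oxazaborole) and BH3·SMe2 in THF at −30 °C, the alkenyl flank acting as the large group, should give (1S,6S)-6-[(tert-butyldimethylsilyl)oxy]-3-ethynyl-2,4,4-trimethylcyclohex-2-en-1-ol F4. Desilylation of F4 with Bu4NF in THF comes back to the route at 8.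

Further compounds
F1 | step 11 | (1S,2S)-3,5,5-trimethyl-4-[(E)-2-(4,4,5,5-tetramethyl-1,3,2-dioxaborolan-2-yl)ethenyl]cyclohex-3-ene-1,2-diol | CC1(C)OB(/C=C/C2=C(C)[C@H](O)[C@@H](O)CC2(C)C)OC1(C)C
F2 | step 10 | diethyl [(2E)-5-[(3S,4S)-3,4-dihydroxy-2,6,6-trimethylcyclohex-1-en-1-yl]-3-methylpent-2-en-4-yn-1-yl]phosphonate | CCOP(=O)(OCC)C/C=C(\C)C#CC1=C(C)[C@H](O)[C@@H](O)CC1(C)C
F3 | step 10 | (2E,4E,6E,8E,10E)-11-iodo-2,7-dimethyldodeca-2,4,6,8,10-pentaenal | O=C/C(C)=C/C=C/C=C(C)/C=C/C=C(\C)I
F4 | step 6 | (1S,6S)-6-[(tert-butyldimethylsilyl)oxy]-3-ethynyl-2,4,4-trimethylcyclohex-2-en-1-ol | CC1=C(C#C)C(C)(C)C[C@H](O[Si](C)(C)C(C)(C)C)[C@H]1O
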